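**Retrosynthetic overview**
- The (5E) target is made last by photochemical E/Z equilibration of its (5Z) isomer; the acetate is exchanged in from a silyl ether.
- C4–Br comes from the enol OH of a 5-(bromomethylidene)tetronic acid (Vilsmeier-type bromodehydroxylation).
- The butenolide, the only ring, is closed once at C3–C4 by an intramolecular ester-enolate aldol (Dieckmann/Claisen-type) addition onto the ester carbonyl of an α-acyloxy-β-bromoacrylate, which is unmasked in the same pot by E1cB loss of HBr.
- That precursor is the ester of two separately made fragments: (R)-3-silyloxyhexanoic acid (Noyori hydrogenation sets the stereocentre) and ethyl 3,3-dibromolactate (from ethyl pyruvate).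

Assumption: the SMILES is read as (1′R),(5E), i.e. the exocyclic Br is syn to C4 and anti to the ring oxygen.

**Fragment A**

Step 1
Reactants: 1, methyl 3-oxohexanoate
Product: 2, methyl (3R)-3-hydroxyhexanoate
Conditions: H2 (50 atm), RuCl2[(R)-BINAP] (0.1 mol %), MeOH, 50 °C
Reagents that add atoms: none (H2 only)
Why: Noyori asymmetric hydrogenation of a β-keto ester; the chelated (R)-BINAP–Ru hydride reduces one carbonyl face to give the (R)-carbinol, the future C1′.

Step 2
Reactants: 2, methyl (3R)-3-hydroxyhexanoate
Product: 3, methyl (3R)-3-[(tert-butyldimethylsilyl)oxy]hexanoate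
Conditions: TBSCl, imidazole, DMF, rt
Reagents that add atoms: tert-butyldimethylsilyl chloride, CC(C)(C)[Si](C)(C)Cl
Why: Silylation; the TBS ether is base-stable and a poor leaving group, so the β-oxygen survives the later enolate step, and the stereocentre is untouched.

Step 3
Reactants: 3, methyl (3R)-3-[(tert-butyldimethylsilyl)oxy]hexanoate
Product: 4, (3R)-3-[(tert-butyldimethylsilyl)oxy]hexanoic acid
Conditions: LiOH·H2O, THF/MeOH/H2O, 0 °C to rt; then pH 4
Reagents that add atoms: lithium hydroxide, [Li+].[OH-]
Why: Ester saponification (BAc2) under mild conditions that leave the TBS ether and the stereocentre intact.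

**Fragment B**

Step 4
Reactants: 5, ethyl pyruvate
Product: 6, ethyl 3,3-dibromo-2-oxopropanoate
Conditions: Br2 (2.1 equiv), cat. H2SO4, CH2Cl2, 0 to 40 °C
Reagents that add atoms: bromine, BrBr
Why: Acid-catalysed enol bromination; the methyl group is the only enolisable position and stoichiometry stops it at the dibromide.

Step 5
Reactants: 6, ethyl 3,3-dibromo-2-oxopropanoate
Product: 7, ethyl 3,3-dibromo-2-hydroxypropanoate (racemic)
Conditions: NaBH4 (0.3 equiv), EtOH, −40 °C; AcOH quench
Reagents that add atoms: none
Why: Chemoselective borohydride reduction of the activated α-keto carbonyl; the new centre is racemic but becomes sp2 in step 7.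

**Union and endgame**

Step 6
Reactants: 4, (3R)-3-[(tert-butyldimethylsilyl)oxy]hexanoic acid; 7, ethyl 3,3-dibromo-2-hydroxypropanoate
Product: 8, ethyl 3,3-dibromo-2-{[(3R)-3-(tert-butyldimethylsilyloxy)hexanoyl]oxy}propanoate (about 1:1 epimers at the new acyloxy-bearing carbon)
Conditions: 4, 1-chloro-N,N,2-trimethylprop-1-en-1-amine (Ghosez reagent), CH2Cl2, 0 °C; then 7, pyridine, 0 °C to rt
Reagents that add atoms: none
Why: Neutral acid-chloride formation followed by O-acylation (esterification); pyridine is too weak a base to trigger HBr loss.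

Step 7 (key ring closure)
Reactants: 8
Product: 9, (5Z)-5-(bromomethylidene)-3-[(1R)-1-(tert-butyldimethylsilyloxy)butyl]-4-hydroxyfuran-2(5H)-one
Conditions: LiHMDS (3.3 equiv), THF, −78 °C (8 added to the base), to −40 °C; cold pH 4 buffer quench; used crude
Reagents that add atoms: none
Why: E1cB loss of HBr gives the α-acyloxy-β-bromoacrylate, whose acyl enolate then adds 5-exo to the ester carbonyl and expels ethoxide (Dieckmann-type intramolecular ester aldol/Claisen condensation) to form the C3–C4 bond of the tetronic acid. The bromoalkene forms mainly Z (Br away from the ester carbon), and C1′ is not involved.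

Step 8
Reactants: 9
Product: 10, (5Z)-4-bromo-5-(bromomethylidene)-3-[(1R)-1-(tert-butyldimethylsilyloxy)butyl]furan-2(5H)-one
Conditions: (COBr)2 (1.3 equiv), DMF (1.5 equiv), 2,6-lutidine (1.1 equiv), CH2Cl2, 0 °C to rt
Reagents that add atoms: oxalyl bromide, O=C(Br)C(Br)=O
Why: Vilsmeier–Haack-type bromodehydroxylation: the enol is O-activated by the bromoiminium salt and bromide substitutes at C4 by addition–elimination; lutidine buffers the HBr so the TBS ether survives.

Step 9
Reactants: 10
Product: 11, (1R)-1-[(5Z)-4-bromo-5-(bromomethylidene)-2-oxo-2,5-dihydrofuran-3-yl]butyl acetate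
Conditions: Ac2O (3 equiv), Bi(OTf)3 (2 mol %), MeCN, 0 °C to rt
Reagents that add atoms: acetic anhydride, CC(=O)OC(C)=O
Why: Lewis-acid-catalysed silyl ether to acetate exchange (O-acylation then loss of silyl); the C1′–O bond is never broken, so the (R) configuration is retained.

Step 10
Reactants: 11
Product: 12, (1R)-1-[(5E)-4-bromo-5-(bromomethylidene)-2-oxo-2,5-dihydrofuran-3-yl]butyl acetate (acetoxyfimbrolide, target)
Conditions: hν (350 nm, Pyrex), degassed MeCN, rt, to the photostationary Z/E mixture; separate in the dark (HPLC) and recycle 11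
Reagents that add atoms: none
Why: Photochemical E/Z isomerisation of the exocyclic bromoenol lactone. The E isomer is the less stable geometry, so it is reached by photoequilibration and separation, not selectively, and the stereocentre is unaffected.

**Compound list**
1 | methyl 3-oxohexanoate | CCCC(=O)CC(=O)OC | starting material
2 | methyl (3R)-3-hydroxyhexanoate | CCC[C@@H](O)CC(=O)OC | intermediate
3 | methyl (3R)-3-[(tert-butyldimethylsilyl)oxy]hexanoate | CCC[C@@H](O[Si](C)(C)C(C)(C)C)CC(=O)OC | intermediate
4 | (3R)-3-[(tert-butyldimethylsilyl)oxy]hexanoic acid | CCC[C@@H](O[Si](C)(C)C(C)(C)C)CC(=O)O | intermediate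
5 | ethyl pyruvate | CCOC(=O)C(C)=O | starting material
6 | ethyl 3,3-dibromo-2-oxopropanoate | CCOC(=O)C(=O)C(Br)Br | intermediate
7 | ethyl 3,3-dibromo-2-hydroxypropanoate (racemic) | CCOC(=O)C(O)C(Br)Br | intermediate
8 | ethyl 3,3-dibromo-2-{[(3R)-3-(tert-butyldimethylsilyloxy)hexanoyl]oxy}propanoate (epimer mixture) | CCC[C@@H](O[Si](C)(C)C(C)(C)C)CC(=O)OC(C(Br)Br)C(=O)OCC | intermediate
9 | (5Z)-5-(bromomethylidene)-3-[(1R)-1-(tert-butyldimethylsilyloxy)butyl]-4-hydroxyfuran-2(5H)-one | CCC[C@@H](O[Si](C)(C)C(C)(C)C)C1=C(O)/C(=C/Br)OC1=O | intermediate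
10 | (5Z)-4-bromo-5-(bromomethylidene)-3-[(1R)-1-(tert-butyldimethylsilyloxy)butyl]furan-2(5H)-one | CCC[C@@H](O[Si](C)(C)C(C)(C)C)C1=C(Br)/C(=C/Br)OC1=O | intermediate
11 | (1R)-1-[(5Z)-4-bromo-5-(bromomethylidene)-2-oxo-2,5-dihydrofuran-3-yl]butyl acetate | CCC[C@@H](OC(C)=O)C1=C(Br)/C(=C/Br)OC1=O | intermediate
12 | (1R)-1-[(5E)-4-bromo-5-(bromomethylidene)-2-oxo-2,5-dihydrofuran-3-yl]butyl acetate (acetoxyfimbrolide) | CCC[C@@H](OC(C)=O)C1=C(Br)/C(=C\Br)OC1=O | target

**Totals**
Total step count: 10.
Longest linear sequence: 8 (steps 1–3, then 6–10); the second branch (steps 4–5) runs in parallel and joins at step 6.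

**Three steps most likely to fail**
1. Step 7 (E1cB/Dieckmann cascade). Risks are ketene fragmentation or ethoxide cleavage of the activated enol ester, β-silyloxy elimination, and a fragile β-silyloxy tetronic acid. Fallback: esterify 4 with methyl lactate, run the Dieckmann on that halogen-free ester to the 5-methyl tetronic acid, brominate C4, and only then build the exocyclic bromoalkene (γ-bromination via the 2-silyloxyfuran, elimination to the 5-methylene compound, Br2 addition and dehydrobromination).
2. Step 8 (Vilsmeier bromination). Risks are TBS loss or ionisation at C1′ under HBr. Fallback: do not isolate the tetronic acid; trap the lithium tetronate from step 7 as the C4 triflate (PhNTf2 or Comins' reagent) and convert triflate to bromide by addition–elimination with LiBr.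
3. Step 10 (photoisomerisation). Risks are an unfavourable photostationary ratio and photodebromination. Fallback: set the E geometry kinetically. Run steps 6–7 with ethyl 3,3,3-tribromolactate (from bromal) to reach the 5-(dibromomethylidene) tetronate. On its 4-O-silyl ether, remove the less hindered bromine (syn to the ring oxygen) by Pd(0)/Bu3SnH hydrodebromination, then install C4–Br.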